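Slowness was what cold would cost, and I wanted it priced against what warmth gives to the homo dimer.

    substrate + catalyst → catalyst + product (k1 = 1.72 × 10⁵ M⁻¹ s⁻¹, Ea1 = 19.0 kJ mol⁻¹)
    2 substrate → homo dimer (k2 = 67.1 M⁻¹ s⁻¹, Ea2 = 47.0 kJ mol⁻¹)
    (constants at 5 °C)

the same everywhere: substrate 0.0020 M; catalyst 0.26 mol%; time 6.0 s
- larch: temperature −20 °C
- elm: temperature 5 °C

- percentages count the substrate that a species holds: one homo dimer counts as two
- a doubled species enters its step squared and goes two at a time
- all constants are for 5 °C and move with temperature by the activation energies

- the best flask by amount of product, in percent of the substrate charged; "all alike" if 1.5 percentage points covers them all (larch / elm / all alike)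
- amount of product at the end, in percent of the substrate charged, larch
- amount of product at the end, in percent of the substrate charged, elm

I wrote a for the substrate left, as a fraction of the charge, and reckoned in steps.

1. The catalyst leaves its step unchanged, so that step was pseudo-first-order, with constant κ = 0.894 s⁻¹ in elm and a time of 1.12 s. At the full charge the dimer step ran at 0.268 s⁻¹, a time of 3.73 s. So in elm the catalytic time was shorter than the dimer time, and both were shorter than the 6.0 s allowed.

2. Cold divided the catalytic constant by 2.25 and the dimer constant by 7.44. In larch the ladder therefore read 2.52 s for catalysis, then the 6.0 s allowed, then 27.7 s for the dimer step at the full charge.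

3. I carried one quantity, the loss number b: the rate at which the dimer step takes substrate over the rate at which the catalytic step takes it, at the full charge. It came to 0.300 in elm and 0.0908 in larch. At fraction a the ratio is b·a, since the dimer step goes with the square.

4. With e = exp(−κt), the rate equation gives a = e/(1 + b(1 − e)), and summing the product share along the way gives p = ln[(1 + b)/(1 + b·a)]/b.

5. Elm: a = 0.360%, p = 87.1%. Larch: a = 8.52%, p = 87.2%. These lay within the 1.5 percentage points margin, so I called the flasks alike.

The forecast said all alike, with 87.2% in larch and 87.1% in elm: “the two effects nearly cancel”.

The simulation gave 87.2% in larch and 87.1% in elm, so all alike.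

In elm the catalytic step took substrate 3.3 times as fast as the dimer step at the start, 7.1 times at 0.700 s and 930 times at 6.00 s, the rise that the inverse of b·a describes as a falls. Of elm's dimer turnover up to the asked time, 99.7% was behind it at 3.00 s.

Elm read at 2.5 s keeps b at 0.300, and the shorter time gives a = 8.43% and p = 79.1%. The simulated reading there was 79.1% product with 8.43% substrate.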